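The furan-2,5-dione ring is disconnected across its C3=C4 double bond. C3 (bearing the sixteen-carbon chain) and C4 (bearing the methyl) are the two carbons of a 2-alkyne, and the carbonyl carbons C2 and C5 come from an isocyanate and CO. Because C2 and C5 sit on the same ring heteroatom, either orientation of the unsymmetrical alkyne gives the same ring. One ruthenium-catalysed cocyclization thus builds the whole N-phenylmaleimide, a masked anhydride. The precursor is the linear C19 alkyne whose (S)-configured carbinol oxygen is held as a TBS ether, since the later imide hydrolysis would strip an acetate anyway; the acetate is put on last.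

Key step: step 5

Remark on the chemistry: propyne, 1,12-dibromododecane, (S)-butane-1,3-diol, phenyl isocyanate and CO are taken as commercial; the carbinol oxygen is a spectator in the key step and is carried as its silyl ether, so the acetate is installed only once, after the anhydride is unveiled.

Step 1
Reactants: 1 propyne; 2 1,12-dibromododecane
Product: 4 15-bromopentadec-2-yne, via propynyllithium 3 (not isolated)
Conditions: 1, n-BuLi, THF, −78 °C; then added to 2 (3 equiv), THF/DMPU, −20 °C to rt
Reagents that add atoms: none
Why: SN2 alkylation of a lithium acetylide by a primary bromide in a dipolar cosolvent should stop at monoalkylation when the acetylide is added to an excess of the dibromide, which is recovered.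

Step 2
Reactants: 5 (S)-butane-1,3-diol
Product: 6 (3S)-3-hydroxybutyl 4-methylbenzenesulfonate
Conditions: TsCl (1.0 equiv), Et3N, CH2Cl2, −20 to 0 °C
Reagents that add atoms: p-toluenesulfonyl chloride, Cc1ccc(cc1)S(=O)(=O)Cl
Why: Sterically controlled selective sulfonylation should tosylate the primary hydroxyl and leave the secondary one, and with it the stereocenter, untouched.

Step 3
Reactants: 6 (3S)-3-hydroxybutyl 4-methylbenzenesulfonate
Product: 7 (3S)-3-[(tert-butyldimethylsilyl)oxy]butyl 4-methylbenzenesulfonate
Conditions: TBSCl, imidazole, DMF, 0 °C to rt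
Reagents that add atoms: tert-butyldimethylsilyl chloride, CC(C)(C)[Si](C)(C)Cl
Why: Imidazole-mediated silylation of the secondary alcohol is a standard protection, and the weak base should not trigger oxetane formation from the hydroxy tosylate.

Step 4
Reactants: 4 15-bromopentadec-2-yne; 7 (3S)-3-[(tert-butyldimethylsilyl)oxy]butyl 4-methylbenzenesulfonate
Product: 9 tert-butyldimethyl{[(2S)-nonadec-17-yn-2-yl]oxy}silane, via pentadec-13-ynylmagnesium bromide 8 (not isolated)
Conditions: 4 (1.3 equiv), Mg, THF, 40 °C; then 7, Li2CuCl4 (cat.), THF, −78 °C to rt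
Reagents that add atoms: none
Why: Copper-catalysed cross-coupling of a primary alkyl Grignard reagent with a primary tosylate (Kochi–Schlosser type) should join the two sp3 carbons; the internal alkyne has no acidic hydrogen, the silyl ether is inert, and the stereocenter two carbons away is not involved.

Step 5
Reactants: 9 tert-butyldimethyl{[(2S)-nonadec-17-yn-2-yl]oxy}silane; 10 phenyl isocyanate; 11 carbon monoxide
Product: 12 3-{(15S)-15-[(tert-butyldimethylsilyl)oxy]hexadecyl}-4-methyl-1-phenyl-1H-pyrrole-2,5-dione
Conditions: Ru3(CO)12 (cat.), 10 (2 equiv), 11 (1 atm), mesitylene, 130 °C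
Reagents that add atoms: none
Why: On a zerovalent ruthenium carbonyl fragment the triple bond of 9 and the C=N bond of 10 should couple oxidatively to a five-membered metallacycle (Ru, the two former alkyne carbons, the isocyanate carbon and nitrogen); migratory insertion of CO enlarges it to a six-membered acyl metallacycle, from which reductive elimination expels the imide and regenerates the catalyst. The closest known reaction type is the Ru3(CO)12-catalysed three-component (2+2+1) cocyclization of internal alkynes, isocyanates and CO to fully substituted maleimides, in which dialkyl alkynes and aryl isocyanates are ordinary partners. The single ring, the five-membered imide, is closed at the metal by that reductive elimination and not by a polar ring closure, two C–C(=O) bonds and one C(=O)–N bond being made in the one operation. No stereocenter is formed; the existing (S)-carbinol centre lies fourteen methylenes from the reacting carbons and, as a silyl ether in a neutral aprotic medium, has no pathway for epimerization. Regioselectivity is not required, because the nitrogen bridges both carbonyls and the two orientations of the methyl alkyl alkyne lead to the same imide. What is required is chemoselectivity for cross-cyclization over alkyne cyclotrimerization, cyclopentadienone formation and isocyanate trimerization; it is secured by the CO atmosphere, the excess of isocyanate and the substrate itself, an unstrained dialkyl alkyne free of O–H, N–H or chelating groups.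

Step 6
Reactants: 12 3-{(15S)-15-[(tert-butyldimethylsilyl)oxy]hexadecyl}-4-methyl-1-phenyl-1H-pyrrole-2,5-dione
Product: 15 3-[(15S)-15-hydroxyhexadecyl]-4-methylfuran-2,5-dione, via dipotassium maleate salt 13 (not isolated), via silyl ether anhydride 14 (not isolated)
Conditions: KOH, THF/MeOH/H2O, reflux; evaporate THF/MeOH; then 3 M aq HCl, THF, rt
Reagents that add atoms: potassium hydroxide (its oxygen becomes ring O1), [K+].[OH-]
Why: Alkaline hydrolysis of the N-aryl imide should cleave both acyl–N bonds to the maleate dianion and aniline; on acidification the cis-dialkylmaleic acid dehydrates spontaneously to the anhydride, and the aqueous acid hydrolyses the secondary silyl ether at the Si–O bond, so the C–O bond and the (S) configuration are retained.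

Step 7
Reactants: 15 3-[(15S)-15-hydroxyhexadecyl]-4-methylfuran-2,5-dione
Product: 16 (2S)-16-(4-methyl-2,5-dioxo-2,5-dihydrofuran-3-yl)hexadecan-2-yl acetate
Conditions: Ac2O, pyridine, DMAP (cat.), CH2Cl2, 0 °C to rt
Reagents that add atoms: acetic anhydride, CC(=O)OC(C)=O
Why: DMAP-catalysed O-acylation touches only the O–H bond, so the configuration is retained, and the dialkylmaleic anhydride is stable to these conditions because any opened form is reclosed by acetic anhydride.

Compound list
1 | propyne | CC#C | starting material
2 | 1,12-dibromododecane | BrCCCCCCCCCCCCBr | starting material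
3 | propynyllithium | [Li]C#CC | intermediate
4 | 15-bromopentadec-2-yne | CC#CCCCCCCCCCCCCBr | intermediate
5 | (S)-butane-1,3-diol | C[C@H](O)CCO | starting material
6 | (3S)-3-hydroxybutyl 4-methylbenzenesulfonate | C[C@H](O)CCOS(=O)(=O)c1ccc(C)cc1 | intermediate
7 | (3S)-3-[(tert-butyldimethylsilyl)oxy]butyl 4-methylbenzenesulfonate | C[C@H](O[Si](C)(C)C(C)(C)C)CCOS(=O)(=O)c1ccc(C)cc1 | intermediate
8 | pentadec-13-ynylmagnesium bromide | CC#CCCCCCCCCCCCC[Mg]Br | intermediate
9 | tert-butyldimethyl{[(2S)-nonadec-17-yn-2-yl]oxy}silane | CC(C)(C)[Si](C)(C)O[C@@H](C)CCCCCCCCCCCCCCC#CC | intermediate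
10 | phenyl isocyanate | O=C=Nc1ccccc1 | starting material
11 | carbon monoxide | [C-]#[O+] | starting material
12 | 3-{(15S)-15-[(tert-butyldimethylsilyl)oxy]hexadecyl}-4-methyl-1-phenyl-1H-pyrrole-2,5-dione | CC(C)(C)[Si](C)(C)O[C@@H](C)CCCCCCCCCCCCCCC1=C(C)C(=O)N(c2ccccc2)C1=O | intermediate
13 | dipotassium (2Z)-2-{(15S)-15-[(tert-butyldimethylsilyl)oxy]hexadecyl}-3-methylbut-2-enedioate | [K+].[K+].[O-]C(=O)/C(C)=C(/CCCCCCCCCCCCCC[C@H](C)O[Si](C)(C)C(C)(C)C)C(=O)[O-] | intermediate
14 | 3-{(15S)-15-[(tert-butyldimethylsilyl)oxy]hexadecyl}-4-methylfuran-2,5-dione | CC(C)(C)[Si](C)(C)O[C@@H](C)CCCCCCCCCCCCCCC1=C(C)C(=O)OC1=O | intermediate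
15 | 3-[(15S)-15-hydroxyhexadecyl]-4-methylfuran-2,5-dione | O[C@@H](C)CCCCCCCCCCCCCCC1=C(C)C(=O)OC1=O | intermediate
16 | (2S)-16-(4-methyl-2,5-dioxo-2,5-dihydrofuran-3-yl)hexadecan-2-yl acetate | CC(=O)O[C@@H](C)CCCCCCCCCCCCCCC1=C(C)C(=O)OC1=O | target

Total step count: 7.
Longest linear sequence: 6 steps (5 → 6 → 7 → 9 → 12 → 15 → 16, steps 2 to 7); the other branch (step 1) joins at step 4.

Steps most likely to fail

Step 5. The alkyne may be diverted into cyclotrimerization or cyclopentadienone formation, or the isocyanate may trimerize before the cross-cyclization turns over. The fallback sets out from 9 and replaces the carbonylative assembly by a nickel-catalysed reductive double carboxylation of the internal alkyne with CO2 (Ni(acac)2, 2,2'-bipyridine, Zn powder, MgBr2, DMF, CO2 1 atm, rt). Zerovalent nickel generated by zinc should form a nickelalactone from the alkyne and CO2, and a second, MgBr2-assisted carboxylation should give magnesium (2Z)-2-{(15S)-15-[(tert-butyldimethylsilyl)oxy]hexadecyl}-3-methylbut-2-enedioate F1. Acidic work-up closes F1 to the silyl ether anhydride 14, and stirring 14 with 3 M aq HCl in THF, as in the second half of step 6, should give 15, where the fallback rejoins the route without an imide stage.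

Step 4. Formation of the Grignard reagent from the waxy bromoalkyne may be eroded by Wurtz-type homocoupling, or the copper-catalysed displacement may be slow enough for the tosylate to be lost to side reactions. The fallback is a Julia-type sulfone alkylation that sets out from 7. Displacement with PhSO2Na (DMF, 60 °C) should give (S)-tert-butyldimethyl{[4-(phenylsulfonyl)butan-2-yl]oxy}silane F2. Deprotonation with n-BuLi (THF/DMPU, −78 °C) gives the α-lithio sulfone F3, and alkylation with bromide 4 should give tert-butyldimethyl{[(2S)-4-(phenylsulfonyl)nonadec-17-yn-2-yl]oxy}silane F4 as both C4 epimers. Reductive desulfonylation with Na(Hg) and Na2HPO4 in MeOH/THF leaves the isolated alkyne and the silyl ether alone and returns to the route at 9.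

Step 6. Cleavage of the silyl ether may lag behind ring closure in the aqueous acid, and during the prolonged acid exposure the liberated alcohol can begin to acylate on the anhydride of another molecule. The fallback uncouples deprotection from ring exchange and sets out from 12. HF·pyridine in THF (0 °C to rt) should give 3-[(15S)-15-hydroxyhexadecyl]-4-methyl-1-phenyl-1H-pyrrole-2,5-dione F5. KOH in THF/MeOH/H2O at reflux then gives dipotassium (2Z)-2-[(15S)-15-hydroxyhexadecyl]-3-methylbut-2-enedioate F6, and only a brief acidification (aq HCl, 0 °C) is needed to close the anhydride, returning to the route at 15.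

Further compounds
F1 | step 5 | magnesium (2Z)-2-{(15S)-15-[(tert-butyldimethylsilyl)oxy]hexadecyl}-3-methylbut-2-enedioate | [Mg+2].[O-]C(=O)/C(C)=C(/CCCCCCCCCCCCCC[C@H](C)O[Si](C)(C)C(C)(C)C)C(=O)[O-]
F2 | step 4 | (S)-tert-butyldimethyl{[4-(phenylsulfonyl)butan-2-yl]oxy}silane | C[C@H](O[Si](C)(C)C(C)(C)C)CCS(=O)(=O)c1ccccc1
F3 | step 4 | α-lithio derivative of (S)-tert-butyldimethyl{[4-(phenylsulfonyl)butan-2-yl]oxy}silane | C[C@H](O[Si](C)(C)C(C)(C)C)CC([Li])S(=O)(=O)c1ccccc1
F4 | step 4 | tert-butyldimethyl{[(2S)-4-(phenylsulfonyl)nonadec-17-yn-2-yl]oxy}silane (both C4 epimers) | C[C@H](O[Si](C)(C)C(C)(C)C)CC(CCCCCCCCCCCCC#CC)S(=O)(=O)c1ccccc1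
F5 | step 6 | 3-[(15S)-15-hydroxyhexadecyl]-4-methyl-1-phenyl-1H-pyrrole-2,5-dione | O[C@@H](C)CCCCCCCCCCCCCCC1=C(C)C(=O)N(c2ccccc2)C1=O
F6 | step 6 | dipotassium (2Z)-2-[(15S)-15-hydroxyhexadecyl]-3-methylbut-2-enedioate | [K+].[K+].[O-]C(=O)/C(C)=C(/CCCCCCCCCCCCCC[C@H](C)O)C(=O)[O-]
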